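The runs are simulated on assumed constants; scatter was added.

Saturday's flask and Friday's held the same 0.500 M of starting material, but Friday's also began with 0.250 M of target.

| setting | Saturday's | Wednesday's | Friday's | Monday's | Sunday's |
|---|---|---|---|---|---|
| starting material | 0.500 M | 0.200 M | 0.500 M | 0.750 M | 1.50 M |
| target |  |  | 0.250 M |  |  |
| time |  |  |  |  | 170 min |

| run | time / min | [target] / M |
|---|---|---|
| Saturday's run | 24 | 0.078 |
| Saturday's run | 49 | 0.111 |
| Saturday's run | 73 | 0.135 |
| Saturday's run | 97 | 0.141 |
| Saturday's run | 120 | 0.146 |
| Saturday's run | 150 | 0.151 |
| Saturday's run | 170 | 0.156 |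
| Wednesday's run | 24 | 0.037 |
| Wednesday's run | 49 | 0.060 |
| Wednesday's run | 73 | 0.068 |
| Wednesday's run | 97 | 0.071 |
| Wednesday's run | 120 | 0.077 |
| Wednesday's run | 150 | 0.082 |
| Wednesday's run | 170 | 0.086 |
| Friday's run | 24 | 0.332 |
| Friday's run | 49 | 0.365 |
| Friday's run | 73 | 0.380 |
| Friday's run | 97 | 0.390 |
| Friday's run | 120 | 0.398 |
| Friday's run | 150 | 0.405 |
| Friday's run | 170 | 0.404 |
| Monday's run | 24 | 0.104 |
| Monday's run | 49 | 0.150 |
| Monday's run | 73 | 0.163 |
| Monday's run | 97 | 0.180 |
| Monday's run | 120 | 0.186 |
| Monday's run | 150 | 0.192 |
| Monday's run | 170 | 0.194 |

(each reading ± 0.003 M)

1. reaction order in [starting material] at the outset, round the charge of the Saturday's run, defined at two percent of the starting material turned into target (one fixed amount of target, the same in the runs compared)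
2. target in the Sunday's run at 170 min, as a share of the starting material charged

By 170 min, Friday's flask had gained 0.154 M and Saturday's 0.156 M, about the same, so I left target out of my reckoning.

At 170 min, target stood at 43.0% of the charge in Wednesday's flask, 31.2% in Saturday's and 25.9% in Monday's. So I followed one molecule of starting material. I supposed that at each moment it could react alone, to target or otherwise, or pair with a neighbour, and that pairing grew with [starting material]. On that supposition its chance of becoming target (the selectivity) falls as [starting material] rises. I named the even point E: the [starting material] where pairing consumes as much as the single-molecule steps together. Summing the chance until the starting material is used up gives [target] = G ln(1 + charge/E), with G one constant for these flasks. I took the readings at 170 min as near that end, though Saturday's flask still went from 0.151 M at 150 min to 0.156 M.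

I tried E = 0.200 M, Wednesday's charge. The law then puts Saturday's target over Wednesday's at 1.81, and the readings give 1.81. Wednesday's reading gave G = 0.124 M, and so 17.7% for Sunday's flask.

The weak link was that small reading, with its scatter of 0.003 M. Saturday's larger reading gave G = 0.125 M, and so 17.8% for Sunday's flask, which I committed to. In my picture target forms from one molecule, so I committed to order 1 as well.

The forecast, which differs from my numbers, gave 0.85 and 16.7%: “Yield falls with charge.”

The flask gave order 1.0 and 18.3%.

    starting material → target (0.008340 min⁻¹)
    2 starting material → side product (0.03714 M⁻¹ min⁻¹)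
    starting material → decomposed substrate (0.007440 min⁻¹)
    starting material → target (0.002244 min⁻¹)

At one amount of target, Monday's rate stood at 1.5 times Saturday's, on 1.50 times the charge. With E = 0.200 M, the law gave Monday's flask 25.9% of its charge as target. Target made in Wednesday's flask came to a quarter of the charge at 39.6 min, and in Monday's flask later, at 119 min.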